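**Plan**
- Locants used throughout: C1 furanone C=O, C2 furanone CH, C3 furanone C–O, C4=C5 with C15H2OH on C4, C6 CH–O-angelate, C7/C8 lactone ring fusion (O on C8), C9 CH2, C10 C(CH3)–O, C11=C13 methylene, C12 lactone C=O.
- Retrosynthetic cuts, in order: the C6 ester; the C3–O bond of the 3(2H)-furanone (back to a C1 ketone, a masked C3 ketone and the C10 hydroxyl); C11=C13; then C1–C10. This last cut is possible because C1 (furanone carbonyl) and C10 (the methyl-bearing ring carbon on the furanone oxygen) are neighbouring carbons of the ten-membered ring that both carry oxygen, so both can come from carbonyl groups (an aldehyde and a methyl ketone) joined by reductive ketyl (pinacol) coupling.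
- The open chain is cut at C3–C4 (acyl–alkenyl coupling), C4=C5 (alkyne, anti hydrostannation), C5–C6 (acetylide addition), C8–C9 (allylation) and C7–C11 (cyclopropanation of methyl furan-2-carboxylate).
- Forward order: the γ-lactone first (steps 1–4), then the C1–C6 chain and the C10 ketone (5–17), the ten-membered carbocycle (18), the methylene group (20), the furanone ring (22) and the angelate (24).
- Stereochemistry: C7 from the copper–bis(oxazoline) cyclopropanation, C8 from Felkin–Anh allylation, C6 from catalyst-controlled transfer hydrogenation of an ynone, the Z alkene from anti hydrostannation, C10 from the ketone face taken in the ring closure, the angelate geometry from angelic acid.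

Key step: step 18

Assumption: the (S,S)-bis(oxazoline) copper catalyst of step 1 and the (R,R)-TsDPEN ruthenium catalyst of step 7 are taken to show the sense of induction known for the parent substrates; if either is opposite, the mirror-image ligand is used.

**Route**

Step 1
Reactants: 1 methyl furan-2-carboxylate; 2 ethyl diazoacetate
Product: 3 bicyclic diester 6-ethyl 3-methyl (1S,5S,6S)-2-oxabicyclo[3.1.0]hex-3-ene-3,6-dicarboxylate
Conditions: Cu(OTf)2 (1 mol%), (S,S)-2,2'-isopropylidenebis(4-isopropyl-2-oxazoline) (1.2 mol%), PhNHNH2 (1 mol%), CH2Cl2, 0 °C, slow addition of 2; recrystallisation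
Reagents that add atoms: none
Why: Asymmetric copper-carbenoid cyclopropanation (monovalent copper formed by phenylhydrazine) should take place at the unsubstituted C4=C5 bond of the furan on the exo face, the ligand fixing the three ring centres, one of which becomes C7, and recrystallisation should raise the ester to enantiopurity.

Step 2
Reactants: 3 bicyclic diester
Product: 5 cyclopropane aldehyde ethyl (1S,2S,3S)-2-formyl-3-[(methoxyoxalyl)oxy]cyclopropane-1-carboxylate, via ozonide 4 (not isolated)
Conditions: O3, CH2Cl2, −78 °C; then Me2S, −78 to 23 °C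
Reagents that add atoms: ozone, [O-][O+]=O
Why: Ozonolysis should cleave only the electron-rich enol ether double bond, turning the ring oxygen into an oxalate ester and leaving the acceptor-substituted cyclopropane and its stereocentres untouched.

Step 3
Reactants: 5 cyclopropane aldehyde; 6 allyltrimethylsilane
Product: 7 homoallylic alcohol (the (1S)-1-hydroxybut-3-enyl analogue of 5)
Conditions: BF3·OEt2, CH2Cl2, −78 °C
Reagents that add atoms: none
Why: Hosomi–Sakurai allylation in which the allylsilane should attack the bisected cyclopropanecarbaldehyde anti to the oxalate-bearing ring carbon (Felkin–Anh), setting the C8 carbinol as (S) and forming C8–C9.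

Step 4
Reactants: 7 homoallylic alcohol
Product: 10 lactone aldehyde (2S,3R)-2-allyl-5-oxotetrahydrofuran-3-carbaldehyde, via cyclopropanol 8 (not isolated), via hydroxy ester aldehyde 9 (not isolated)
Conditions: Ba(OH)2·8H2O, MeOH, 0 °C
Reagents that add atoms: none
Why: Cleavage of the oxalate frees a donor–acceptor cyclopropanol that opens by retro-aldol reaction to the C6 aldehyde and the ester-bearing C11 methylene, after which the C8 hydroxyl lactonises onto the ethyl ester, with C7 and C8 substituents trans as the more stable arrangement.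

Step 5
Reactants: 10 lactone aldehyde; 11 tert-butyldimethyl(prop-2-yn-1-yloxy)silane
Product: 14 propargylic alcohols (both C6 epimers), via lithium acetylide 12 (not isolated), via cerium acetylide 13 (not isolated)
Conditions: 11, n-BuLi, THF, −78 °C; CeCl3, −78 °C; then 10, −78 °C; aq. NH4Cl
Reagents that add atoms: none
Why: 1,2-Addition of a weakly basic alkynylcerium reagent to the aldehyde should outrun enolisation at C7 and attack on the lactone; C6 is left uncontrolled because it is oxidised in step 6.

Step 6
Reactants: 14 propargylic alcohols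
Product: 15 ynone (C6 ketone)
Conditions: Dess–Martin periodinane, NaHCO3, CH2Cl2, 0 to 23 °C
Reagents that add atoms: none
Why: Buffered Dess–Martin oxidation should give the alkynyl ketone without epimerising C7 or opening the lactone by β-elimination.

Step 7
Reactants: 15 ynone
Product: 16 (6R)-propargylic alcohol
Conditions: Ru[(R,R)-TsNCHPhCHPhNH](p-cymene) (2 mol%), i-PrOH, 23 °C
Reagents that add atoms: none
Why: Noyori–Ikariya asymmetric transfer hydrogenation of an alkynyl ketone, in which the catalyst distinguishes alkynyl from alkyl and its preference coincides with Felkin–Anh hydride delivery anti to C8, so the (6R) carbinol should form under neutral conditions that spare C7.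

Step 8
Reactants: 16 (6R)-propargylic alcohol
Product: 17 bis-TBS ether
Conditions: TBSOTf, 2,6-lutidine, CH2Cl2, −78 to 0 °C
Reagents that add atoms: tert-butyldimethylsilyl triflate, CC(C)(C)[Si](C)(C)OS(=O)(=O)C(F)(F)F
Why: Routine silylation of a secondary alcohol with a silyl triflate; TBS is chosen at C6 because it survives the later mildly acidic steps and is a poor neighbouring group.

Step 9
Reactants: 17 bis-TBS ether
Product: 18 C15 alcohol (C6 O-TBS retained)
Conditions: CSA (10 mol%), MeOH/CH2Cl2 1:1, 0 °C
Reagents that add atoms: none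
Why: Acid-catalysed methanolysis should remove the unhindered primary TBS ether much faster than the secondary one next to C7, freeing the hydroxyl that directs step 10.

Step 10
Reactants: 18 C15 alcohol
Product: 19 (Z)-alkenylstannane (Bu3Sn on C4, cis to C6)
Conditions: [Cp*RuCl]4 (2.5 mol%), Bu3SnH (slow addition), CH2Cl2, 23 °C
Reagents that add atoms: tributyltin hydride, CCCC[SnH](CCCC)CCCC
Why: Ruthenium-catalysed trans-hydrostannation in which the free C15 hydroxyl, hydrogen-bonded to the chloride on ruthenium, steers tin to the proximal carbon C4 and anti addition places tin cis to C6, which fixes the later Z relation of C3 and C6; lactone and terminal alkene are tolerated.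

Step 11
Reactants: 19 (Z)-alkenylstannane
Product: 20 TBDPS ether of 19
Conditions: TBDPSCl, imidazole, CH2Cl2, 0 to 23 °C
Reagents that add atoms: tert-butyl(chloro)diphenylsilane, CC(C)(C)[Si](Cl)(c1ccccc1)c1ccccc1
Why: Routine silylation of the primary allylic alcohol; TBDPS is taken because it has to outlast aqueous acid and the cleavage of the C6 TBS ether.

Step 12
Reactants: 21 3-[(4-methoxybenzyl)oxy]propanoic acid
Product: 22 3-[(4-methoxybenzyl)oxy]propanoyl chloride
Conditions: (COCl)2, DMF (cat.), CH2Cl2, 0 to 23 °C; concentrated and used crude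
Reagents that add atoms: oxalyl chloride, O=C(Cl)C(=O)Cl
Why: Standard acid chloride formation through the Vilsmeier-type chloroiminium intermediate, mild enough for the PMB ether.

Step 13
Reactants: 20 TBDPS ether of 19; 22 acid chloride
Product: 23 (Z)-enone (C3 ketone, C1 O-PMB)
Conditions: Pd2(dba)3 (5 mol%), tri(2-furyl)phosphine (20 mol%), CuI (10 mol%), toluene, 50 °C
Reagents that add atoms: none
Why: Stille acylation (oxidative addition of the acyl chloride to zerovalent palladium, tin-to-palladium transfer of the alkenyl group with retention, reductive elimination) should form C3–C4, tri(2-furyl)phosphine and CuI speeding transmetalation of the α-branched stannane and the absence of amine avoiding elimination of the β-alkoxy acyl chloride.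

Step 14
Reactants: 23 (Z)-enone
Product: 24 C3 dioxolane
Conditions: TMSOCH2CH2OTMS (3 equiv), TMSOTf (10 mol%), CH2Cl2, −78 to −20 °C; pyridine quench
Reagents that add atoms: 1,2-bis(trimethylsilyloxy)ethane, C[Si](C)(C)OCCO[Si](C)(C)C
Why: Noyori ketalisation is aprotic, runs cold and is driven by loss of hexamethyldisiloxane, so the α-branched enone should be ketalised without double-bond migration or Z-to-E isomerisation, and at a stage where no other ketone is present.

Step 15
Reactants: 24 C3 dioxolane
Product: 25 C10 methyl ketone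
Conditions: PdCl2 (10 mol%), Cu(OAc)2·H2O (20 mol%), O2 (1 atm), DMA/H2O 7:1, 23 °C
Reagents that add atoms: water, O (source of the ketone oxygen); dioxygen, O=O (terminal oxidant)
Why: Tsuji–Wacker oxidation should convert the only monosubstituted alkene into the methyl ketone by Markovnikov hydroxypalladation, the trisubstituted C4=C5 alkene being inert and the acetate-buffered copper co-oxidant sparing ketal and silyl ethers.

Step 16
Reactants: 25 C10 methyl ketone
Product: 26 C1 alcohol
Conditions: DDQ, CH2Cl2/pH 7 buffer 10:1, 0 °C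
Reagents that add atoms: none
Why: Oxidative PMB cleavage by DDQ (benzylic hydride abstraction, then hydrolysis of the oxocarbenium ion) under buffered conditions leaves silyl ethers, ketal, ketone and lactone untouched.

Step 17
Reactants: 26 C1 alcohol
Product: 27 keto-aldehyde (C1 aldehyde, C10 methyl ketone)
Conditions: Dess–Martin periodinane, NaHCO3, CH2Cl2, 0 °C; used at once
Reagents that add atoms: none
Why: Buffered Dess–Martin oxidation of the primary alcohol; the β-ketal aldehyde is prone to elimination and is therefore not stored.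

Step 18
Reactants: 27 keto-aldehyde
Product: 28 ten-membered C1,C10-diol ((10R), either C1 epimer)
Conditions: SmI2 (0.1 M in THF, 4 equiv), THF, 23 °C, 27 added over 8 h (final 2 mM); aq. NaHCO3
Reagents that add atoms: none
Why: SmI2 transfers one electron to the more easily reduced C1 aldehyde, the samarium-bound ketyl adds to the C10 methyl ketone held on the same trivalent samarium centre, and a second electron and aqueous work-up give the diol, so two electrophilic carbonyl carbons are joined without an acyl anion equivalent. The closest known reaction type is the intramolecular samarium diiodide pinacol coupling of keto-aldehydes to medium and large carbocyclic diols. The ten-membered carbocycle closes by attack of the C1 ketyl carbon on the C10 carbonyl carbon with the oxygen exocyclic (10-exo-trig) under high dilution, and the Z C4=C5 alkene, the C3 ketal and the trans lactone turn the two chain ends toward each other while one samarium bridges both oxygens. C1 is formed without control and is erased by oxidation in step 21. C10 has to arise by addition to the Si face of the ketone, which is expected from the chelated conformer in which C9 is anchored by the C8 centre of the trans lactone and the C10 methyl group points to the outside of the forming ring; this is the untested point of the route. Chemoselectivity rests on the order of reduction (aldehyde before ketone; lactone, ketal, silyl ethers and the isolated alkene are inert to SmI2 in THF without HMPA), and the lactone still lacks the reducible methylene group.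

Step 19
Reactants: 28 C1,C10-diol
Product: 29 bis-TMS ether
Conditions: N-(trimethylsilyl)imidazole (6 equiv), CH2Cl2, 23 to 40 °C
Reagents that add atoms: N-(trimethylsilyl)imidazole, C[Si](C)(C)n1ccnc1
Why: Neutral silyl transfer should mask the secondary and the tertiary hydroxyl so that only the lactone is deprotonated in step 20, TMS being removable later beside TBS and TBDPS.

Step 20
Reactants: 29 bis-TMS ether
Product: 33 α-methylene lactone diol, via Mannich base 30 (not isolated), via ammonium iodide 31 (not isolated), via silylated methylene lactone 32 (not isolated)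
Conditions: LiN(i-Pr)2 (1.3 equiv), THF, −78 °C; CH2=NMe2+ I−, −78 to 0 °C; MeI, MeOH, 23 °C; aq. NaHCO3/CH2Cl2, 23 °C; citric acid, MeOH, 0 °C
Reagents that add atoms: N,N-dimethylmethyleneiminium iodide (Eschenmoser's salt), C=[N+](C)C.[I-]
Why: Eschenmoser methylenation, in which the lactone enolate (the only acidic site) is aminomethylated, the amine is quaternised and eliminated (E1cB) to the exocyclic alkene, and mild acidic methanolysis then removes both TMS ethers while TBS, TBDPS and the ketal stay.

Step 21
Reactants: 33 α-methylene lactone diol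
Product: 34 α-hydroxy ketone (C1 ketone, C10 hydroxyl)
Conditions: IBX, DMSO, 23 °C
Reagents that add atoms: none
Why: IBX oxidises the secondary alcohol of a 1,2-diol to the α-ketol without glycol cleavage, and the tertiary C10 hydroxyl cannot react.

Step 22
Reactants: 34 α-hydroxy ketone
Product: 36 furanone (C6 O-TBS, C15 O-TBDPS), via hydroxy diketone 35 (not isolated)
Conditions: p-TsOH·H2O (0.2 equiv), acetone/H2O 10:1, 23 °C
Reagents that add atoms: none
Why: Ketal hydrolysis unmasks the C3 ketone, the C10 hydroxyl adds to it across the ring (5-exo-trig hemiketal) and loss of water toward C2 gives the vinylogous ester, the known acid cyclodehydration of α'-hydroxy 1,3-diketones to 3(2H)-furanones; the C6 oxygen stays silylated and cannot compete.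

Step 23
Reactants: 36 furanone
Product: 37 C6 alcohol
Conditions: HF·pyridine, pyridine, THF, 0 to 23 °C
Reagents that add atoms: none
Why: Buffered HF·pyridine should cleave the secondary TBS ether faster than the more acid-stable primary TBDPS ether.

Step 24
Reactants: 37 C6 alcohol; 38 angelic acid
Product: 40 C6 angelate (C15 O-TBDPS), via mixed anhydride 39 (not isolated)
Conditions: 38, 2,4,6-trichlorobenzoyl chloride, Et3N, toluene, 23 °C; then 37, toluene, 75 °C
Reagents that add atoms: none
Why: Yamaguchi esterification through the mixed 2,4,6-trichlorobenzoic anhydride without DMAP is the established way to acylate hindered secondary alcohols with angelic acid without isomerisation to the tiglate.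

Step 25
Reactants: 40 C6 angelate
Product: 41 target CNP0176514.1
Conditions: HF·pyridine (excess), THF, 0 to 23 °C
Reagents that add atoms: none
Why: Fluoride cleavage of the primary silyl ether under acidic, non-nucleophilic conditions should leave the methylene lactone, the furanone and the angelate intact.

**Compound list**

1 | methyl furan-2-carboxylate | COC(=O)c1ccco1 | starting material
2 | ethyl diazoacetate | CCOC(=O)C=[N+]=[N-] | starting material
3 | 6-ethyl 3-methyl (1S,5S,6S)-2-oxabicyclo[3.1.0]hex-3-ene-3,6-dicarboxylate (ethyl ester exo) | COC(=O)C1=C[C@H]2[C@H](C(=O)OCC)[C@H]2O1 | intermediate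
4 | ozonide of 3 (1,2,4-trioxolane across the former C3=C4 enol ether bond) | COC(=O)C12O[C@@H]3[C@@H](C(=O)OCC)[C@@H]3C(OO1)O2 | intermediate
5 | ethyl (1S,2S,3S)-2-formyl-3-[(2-methoxy-2-oxoacetyl)oxy]cyclopropane-1-carboxylate | O=C[C@H]1[C@H](C(=O)OCC)[C@H]1OC(=O)C(=O)OC | intermediate
6 | allyltrimethylsilane | C=CC[Si](C)(C)C | starting material
7 | ethyl 2-[(1S)-1-hydroxybut-3-en-1-yl]-3-[(2-methoxy-2-oxoacetyl)oxy]cyclopropane-1-carboxylate, ring configured as in 5 | C=CC[C@H](O)[C@H]1[C@H](C(=O)OCC)[C@H]1OC(=O)C(=O)OC | intermediate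
8 | cyclopropanol: 7 without the methoxyoxalyl group | C=CC[C@H](O)[C@H]1[C@H](C(=O)OCC)[C@H]1O | intermediate
9 | ethyl (3R,4S)-3-formyl-4-hydroxyhept-6-enoate | C=CC[C@H](O)[C@H](C=O)CC(=O)OCC | intermediate
10 | (2S,3R)-2-allyl-5-oxotetrahydrofuran-3-carbaldehyde (trans; CHO is C6, ring CH is C7, OCH is C8) | O=C1C[C@@H](C=O)[C@H](CC=C)O1 | intermediate
11 | tert-butyldimethyl(prop-2-yn-1-yloxy)silane | C#CCO[Si](C)(C)C(C)(C)C | starting material
12 | lithium acetylide of 11 | [Li]C#CCO[Si](C)(C)C(C)(C)C | intermediate
13 | dichlorocerium acetylide of 11 | Cl[Ce](Cl)C#CCO[Si](C)(C)C(C)(C)C | intermediate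
14 | trans-5-allyl-4-[1-hydroxy-4-(tert-butyldimethylsilyloxy)but-2-yn-1-yl]dihydrofuran-2(3H)-one, C7 and C8 as in 10, both C6 epimers | O=C1C[C@@H](C(O)C#CCO[Si](C)(C)C(C)(C)C)[C@H](CC=C)O1 | intermediate
15 | ynone: trans-5-allyl-4-[4-(tert-butyldimethylsilyloxy)but-2-ynoyl]dihydrofuran-2(3H)-one, C7 and C8 as in 10 | O=C1C[C@@H](C(=O)C#CCO[Si](C)(C)C(C)(C)C)[C@H](CC=C)O1 | intermediate
16 | (6R)-propargylic alcohol: the single C6 epimer of 14 with (R)-carbinol | O=C1C[C@@H]([C@@H](O)C#CCO[Si](C)(C)C(C)(C)C)[C@H](CC=C)O1 | intermediate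
17 | C6,C15-bis(tert-butyldimethylsilyl) ether of 16 | O=C1C[C@@H]([C@@H](O[Si](C)(C)C(C)(C)C)C#CCO[Si](C)(C)C(C)(C)C)[C@H](CC=C)O1 | intermediate
18 | C15 alcohol: C6 O-TBS propargylic ether with free primary propargylic hydroxyl | O=C1C[C@@H]([C@@H](O[Si](C)(C)C(C)(C)C)C#CCO)[C@H](CC=C)O1 | intermediate
19 | (Z)-alkenylstannane: C5H=C4(SnBu3)–C15H2OH, tin cis to C6, C6 O-TBS | O=C1C[C@@H]([C@@H](O[Si](C)(C)C(C)(C)C)/C=C(CO)\[Sn](CCCC)(CCCC)CCCC)[C@H](CC=C)O1 | intermediate
20 | C15 tert-butyldiphenylsilyl ether of 19 | O=C1C[C@@H]([C@@H](O[Si](C)(C)C(C)(C)C)/C=C(CO[Si](c2ccccc2)(c3ccccc3)C(C)(C)C)\[Sn](CCCC)(CCCC)CCCC)[C@H](CC=C)O1 | intermediate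
21 | 3-[(4-methoxybenzyl)oxy]propanoic acid | COc1ccc(COCCC(=O)O)cc1 | starting material
22 | 3-[(4-methoxybenzyl)oxy]propanoyl chloride | COc1ccc(COCCC(=O)Cl)cc1 | intermediate
23 | (Z)-enone: C3 ketone on C4, C1 O-PMB, C6 O-TBS, C15 O-TBDPS, allyl on C8 | O=C1C[C@@H]([C@@H](O[Si](C)(C)C(C)(C)C)/C=C(CO[Si](c2ccccc2)(c3ccccc3)C(C)(C)C)\C(=O)CCOCc4ccc(OC)cc4)[C@H](CC=C)O1 | intermediate
24 | C3 1,3-dioxolane of 23 | O=C1C[C@@H]([C@@H](O[Si](C)(C)C(C)(C)C)/C=C(CO[Si](c2ccccc2)(c3ccccc3)C(C)(C)C)\C4(OCCO4)CCOCc5ccc(OC)cc5)[C@H](CC=C)O1 | intermediate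
25 | C10 methyl ketone: 24 with the allyl group oxidised to 2-oxopropyl | O=C1C[C@@H]([C@@H](O[Si](C)(C)C(C)(C)C)/C=C(CO[Si](c2ccccc2)(c3ccccc3)C(C)(C)C)\C4(OCCO4)CCOCc5ccc(OC)cc5)[C@H](CC(C)=O)O1 | intermediate
26 | C1 alcohol: 25 without the PMB group | O=C1C[C@@H]([C@@H](O[Si](C)(C)C(C)(C)C)/C=C(CO[Si](c2ccccc2)(c3ccccc3)C(C)(C)C)\C4(OCCO4)CCO)[C@H](CC(C)=O)O1 | intermediate
27 | keto-aldehyde: C1 aldehyde, C3 dioxolane, (Z)-C4=C5, C6 O-TBS, C15 O-TBDPS, C10 methyl ketone on the (7R,8S) lactone | O=C1C[C@@H]([C@@H](O[Si](C)(C)C(C)(C)C)/C=C(CO[Si](c2ccccc2)(c3ccccc3)C(C)(C)C)\C4(OCCO4)CC=O)[C@H](CC(C)=O)O1 | intermediate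
28 | ten-membered C1,C10-diol, (10R), either C1 epimer; C3 dioxolane, C6 O-TBS, C15 O-TBDPS | O=C1O[C@H]2C[C@@](C)(O)C(O)CC3(OCCO3)/C(CO[Si](c4ccccc4)(c5ccccc5)C(C)(C)C)=C\[C@H](O[Si](C)(C)C(C)(C)C)[C@@H]2C1 | intermediate
29 | C1,C10-bis(trimethylsilyl) ether of 28 | O=C1O[C@H]2C[C@@](C)(O[Si](C)(C)C)C(O[Si](C)(C)C)CC3(OCCO3)/C(CO[Si](c4ccccc4)(c5ccccc5)C(C)(C)C)=C\[C@H](O[Si](C)(C)C(C)(C)C)[C@@H]2C1 | intermediate
30 | Mannich base: 29 with CH2NMe2 on C11 | O=C1O[C@H]2C[C@@](C)(O[Si](C)(C)C)C(O[Si](C)(C)C)CC3(OCCO3)/C(CO[Si](c4ccccc4)(c5ccccc5)C(C)(C)C)=C\[C@H](O[Si](C)(C)C(C)(C)C)[C@@H]2C1CN(C)C | intermediate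
31 | trimethylammonium iodide of 30 | O=C1O[C@H]2C[C@@](C)(O[Si](C)(C)C)C(O[Si](C)(C)C)CC3(OCCO3)/C(CO[Si](c4ccccc4)(c5ccccc5)C(C)(C)C)=C\[C@H](O[Si](C)(C)C(C)(C)C)[C@@H]2C1C[N+](C)(C)C.[I-] | intermediate
32 | α-methylene lactone bis-TMS ether | O=C1O[C@H]2C[C@@](C)(O[Si](C)(C)C)C(O[Si](C)(C)C)CC3(OCCO3)/C(CO[Si](c4ccccc4)(c5ccccc5)C(C)(C)C)=C\[C@H](O[Si](C)(C)C(C)(C)C)[C@@H]2C1=C | intermediate
33 | α-methylene lactone C1,C10-diol | O=C1O[C@H]2C[C@@](C)(O)C(O)CC3(OCCO3)/C(CO[Si](c4ccccc4)(c5ccccc5)C(C)(C)C)=C\[C@H](O[Si](C)(C)C(C)(C)C)[C@@H]2C1=C | intermediate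
34 | α-hydroxy ketone: C1 ketone, (10R) tertiary alcohol, C3 dioxolane | O=C1O[C@H]2C[C@@](C)(O)C(=O)CC3(OCCO3)/C(CO[Si](c4ccccc4)(c5ccccc5)C(C)(C)C)=C\[C@H](O[Si](C)(C)C(C)(C)C)[C@@H]2C1=C | intermediate
35 | hydroxy diketone: 34 with free C3 ketone | O=C1O[C@H]2C[C@@](C)(O)C(=O)CC(=O)/C(CO[Si](c3ccccc3)(c4ccccc4)C(C)(C)C)=C\[C@H](O[Si](C)(C)C(C)(C)C)[C@@H]2C1=C | intermediate
36 | furanone: target skeleton with C6 O-TBS and C15 O-TBDPS | C=C1C(=O)O[C@H]2C[C@@]3(C)OC(=CC3=O)/C(CO[Si](c4ccccc4)(c5ccccc5)C(C)(C)C)=C\[C@H](O[Si](C)(C)C(C)(C)C)[C@H]12 | intermediate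
37 | C6 alcohol: target skeleton with free C6 hydroxyl and C15 O-TBDPS | C=C1C(=O)O[C@H]2C[C@@]3(C)OC(=CC3=O)/C(CO[Si](c4ccccc4)(c5ccccc5)C(C)(C)C)=C\[C@H](O)[C@H]12 | intermediate
38 | angelic acid, (Z)-2-methylbut-2-enoic acid | OC(=O)/C(C)=C\C | starting material
39 | angelic 2,4,6-trichlorobenzoic anhydride | O=C(OC(=O)/C(C)=C\C)c1c(Cl)cc(Cl)cc1Cl | intermediate
40 | C15 O-TBDPS ether of the target | C=C1C(=O)O[C@H]2C[C@@]3(C)OC(=CC3=O)/C(CO[Si](c4ccccc4)(c5ccccc5)C(C)(C)C)=C\[C@H](OC(=O)/C(C)=C\C)[C@H]12 | intermediate
41 | CNP0176514.1, (6S,7R,8S,10R), (Z)-C4=C5, angelate at C6 | C=C1C(=O)O[C@H]2C[C@@]3(C)OC(=CC3=O)/C(CO)=C\[C@H](OC(=O)/C(C)=C\C)[C@H]12 | target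

**Step count and risks**

Total: 25 steps. Longest linear sequence: 24 steps (steps 1–11 and 13–25, from 1 to 41); step 12 is a one-step side branch.

Steps most likely to fail:

1. Step 18 (ring closure). The risks are intermolecular ketyl coupling or simple reduction of the aldehyde outrunning cyclisation, and poor facial selectivity at the C10 ketone. The fallback sets out from 27: low-valent titanium (TiCl3(DME)1.5, Zn–Cu couple, DME, reflux, high dilution) would join the same two carbonyl carbons by McMurry coupling to the C1=C10 cyclodecene F1, and OsO4 (cat.) with N-methylmorpholine N-oxide would then dihydroxylate this trialkyl alkene in preference to the hindered, oxygen-flanked C4=C5 alkene, returning to the route at 28. C10 is then set by peripheral attack on an alkene instead of by ketyl addition. Unwanted diol isomers from either approach can be cleaved with NaIO4 back to 27 and recycled.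

2. Step 14 (ketalisation). The risks are loss of the Z geometry, participation of the C6 silyloxy oxygen under Lewis acid (cyclisation toward a furan), or incomplete reaction at the hindered conjugated ketone. The fallback sets out from 23: the far more nucleophilic silylated dithiol (Me3SiS(CH2)3SSiMe3, ZnI2, Et2O, 0 °C) would give the 1,3-dithiane F2 under nearly neutral conditions, and oxidative exchange with PhI(OCOCF3)2 in MeCN containing ethylene glycol would convert it into the dioxolane, returning to the route at 24.

3. Step 13 (acylation). The risk is slow tin-to-palladium transfer from the hindered α-branched stannane, leaving time for protodestannylation or decarbonylation of the acylpalladium species. The fallback sets out from 20: iodine (CH2Cl2, 0 °C) would give the alkenyl iodide F3 with retention; the aldehyde 3-[(4-methoxybenzyl)oxy]propanal F4 would be made from 22 with LiAlH(Ot-Bu)3 (THF, −78 °C). Nozaki–Hiyama–Kishi coupling of the two (CrCl2, NiCl2 (cat.), DMSO, 23 °C; divalent chromium adds only to the aldehyde, lactone and alkene being inert) would give the allylic alcohols F5 as C3 epimers, and Dess–Martin oxidation would return to the route at 23.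

**Further compounds**

F1 | step 18 | C1=C10 cyclodecene (alkene geometry open), C3 dioxolane, C6 O-TBS, C15 O-TBDPS | O=C1O[C@H]2CC(C)=CCC3(OCCO3)/C(CO[Si](c4ccccc4)(c5ccccc5)C(C)(C)C)=C\[C@H](O[Si](C)(C)C(C)(C)C)[C@@H]2C1
F2 | step 14 | C3 1,3-dithiane analogue of 24 | O=C1C[C@@H]([C@@H](O[Si](C)(C)C(C)(C)C)/C=C(CO[Si](c2ccccc2)(c3ccccc3)C(C)(C)C)\C4(SCCCS4)CCOCc5ccc(OC)cc5)[C@H](CC=C)O1
F3 | step 13 | (Z)-C4 alkenyl iodide from 20 | O=C1C[C@@H]([C@@H](O[Si](C)(C)C(C)(C)C)/C=C(CO[Si](c2ccccc2)(c3ccccc3)C(C)(C)C)\I)[C@H](CC=C)O1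
F4 | step 13 | 3-[(4-methoxybenzyl)oxy]propanal | COc1ccc(COCCC=O)cc1
F5 | step 13 | C3 allylic alcohols (both C3 epimers) corresponding to 23 | O=C1C[C@@H]([C@@H](O[Si](C)(C)C(C)(C)C)/C=C(CO[Si](c2ccccc2)(c3ccccc3)C(C)(C)C)\C(O)CCOCc4ccc(OC)cc4)[C@H](CC=C)O1
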